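**Plan**
- **Cuts:** first the three late C–Br bonds (C2–Br, C3–Br, and C6–Br back to C6–SiMe3). Next C4–C5 and C6–C7 of the benzene ring, then the lactone C–O bond and the formyl and acetic acid carbons on neighbouring pyrrole carbons.
- **Enabling feature:** C4–C5–C6–C7 is a four-carbon bridge over the pyrrole bond C3a–C7a, with bromine on C4 and C6. C4 and C7 are therefore the termini of a pyrrole-fused 2-pyranone diene (Br on the lactone α-carbon), and C5–C6 is a terminal alkyne carrying silicon as masked bromine on C6.
- **Ring order, forward:** pyrrole (bought), then the pyranone ring closed on two adjacent pyrrole carbons, then the benzene ring made from it by [4+2] cycloaddition and loss of CO2.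
- **Bromine order:** C4 on the pyranone, then C3, C2 and (ipso, in place of silicon) C6 on the indole.
- **Stereochemistry:** the target has no stereocentre. The two bridgeheads of the transient cycloadduct vanish with CO2, so only regiochemistry has to be controlled.

Key step: step 8

Remark: the indoles carry indole locants and the pyranones carry the locants N1, C2, C3, C3a, C4, C5, O6, C7, C7a of pyrano[3,4-b]pyrrole, so C2, C3, C3a, C4, C7 and C7a are the same atoms before and after the key step. Steps 1 to 5 use simple pyrrole locants. The three starting materials are taken to be commercial.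

Step 1
Reactants: 1 1-tosyl-1H-pyrrole; 2 acetyl chloride
Product: 3 1-(1-tosyl-1H-pyrrol-3-yl)ethan-1-one (3-acetyl-1-tosylpyrrole)
Conditions: AlCl3 (2 equiv), CH2Cl2, 0 °C to rt
Reagents that add atoms: none
Why: Friedel–Crafts acylation in which the N-arylsulfonyl group together with the hard Lewis acid AlCl3 turns the usual α-preference of pyrrole into β-selectivity, the standard entry to 3-acyl-1-sulfonylpyrroles.

Step 2
Reactants: 3 3-acetyl-1-tosylpyrrole
Product: 4 methyl 2-(1-tosyl-1H-pyrrol-3-yl)acetate
Conditions: Tl(NO3)3·3H2O (1.1 equiv), MeOH/HC(OMe)3, rt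
Reagents that add atoms: methanol, CO
Why: Oxidative 1,2-aryl migration of an aryl methyl ketone, in which trivalent thallium adds to the enol ether formed in the acidic methanol and its departure as monovalent thallium pulls the electron-rich pyrrol-3-yl group from the carbonyl carbon onto the former methyl carbon, a conversion established for 3-acetyl-1-arylsulfonylpyrroles that leaves the sulfonamide untouched.

Step 3
Reactants: 4 methyl 2-(1-tosyl-1H-pyrrol-3-yl)acetate
Product: 5 methyl 2-(1H-pyrrol-3-yl)acetate
Conditions: Mg turnings (excess), MeOH, rt, ultrasound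
Reagents that add atoms: none
Why: Reductive desulfonylation by electron transfer from magnesium cleaves the N–S bond because the pyrrolide is a good leaving group, and in methanol the methyl ester can only exchange with itself, so the ester that shields the carboxyl group in step 4 is kept.

Step 4
Reactants: 5 methyl 2-(1H-pyrrol-3-yl)acetate
Product: 7 methyl 2-(2-formyl-1H-pyrrol-3-yl)acetate, via iminium chloride 6 (not isolated)
Conditions: POCl3 (1.1 equiv), DMF (1.2 equiv), ClCH2CH2Cl, 0 °C to rt; then aq NaOAc, rt
Reagents that add atoms: N,N-dimethylformamide, CN(C)C=O; water, O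
Why: Vilsmeier–Haack formylation in which the chloroiminium ion attacks an α-carbon of the free pyrrole, preferring pyrrole C2 next to the slim, weakly donating CH2CO2Me chain as with other 3-alkylpyrroles bearing unbranched chains, while any 5-formyl isomer is removed by chromatography and could not close the lactone of step 6 in any case, and hydrolysis of iminium salt 6 then releases the aldehyde.

Step 5
Reactants: 7 methyl 2-(2-formyl-1H-pyrrol-3-yl)acetate
Product: 8 2-(2-formyl-1H-pyrrol-3-yl)acetic acid
Conditions: LiOH·H2O (1.5 equiv), THF/H2O, 0 °C to rt; then 1 M HCl to pH 3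
Reagents that add atoms: lithium hydroxide, [Li+].[OH-]
Why: Ordinary saponification of an unhindered aliphatic methyl ester, tolerated by the pyrrole-2-carbaldehyde because this vinylogous formamide has no α-hydrogen and is a poor electrophile toward cold dilute hydroxide.

Step 6
Reactants: 8 2-(2-formyl-1H-pyrrol-3-yl)acetic acid
Product: 10 pyrano[3,4-b]pyrrol-5(1H)-one, via mixed anhydride 9 (not isolated)
Conditions: Ac2O, 90 °C, 1 h; evaporation
Reagents that add atoms: none
Why: Cyclodehydration of an ortho-formyl arylacetic acid, in which the formyl oxygen of mixed anhydride 9 attacks the activated acyl carbon (six-membered ring) and loss of the now acidic C4 proton gives the neutral fused 2-pyranone, the way in which 2-benzopyran-3-ones and related heteroaryl-fused pyranones are made from formyl- or acyl-substituted arylacetic acids.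

Step 7
Reactants: 10 pyrano[3,4-b]pyrrol-5(1H)-one
Product: 11 4-bromopyrano[3,4-b]pyrrol-5(1H)-one
Conditions: NBS (1.0 equiv), THF, −78 to −20 °C, dark
Reagents that add atoms: N-bromosuccinimide, O=C1CCC(=O)N1Br
Why: Electrophilic α-bromination of a 2-pyranone that is also a vinylogous amide, directed to C4 because this carbon ends both the dienol ether O6–C7=C7a–C3a=C4 and the dienamine N1–C2=C3–C3a=C4 and because attack there alone gives a cation with an intact aromatic pyrrole, so one equivalent of NBS at low temperature should stop at the C4 monobromide.

Step 8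
Reactants: 11 4-bromopyrano[3,4-b]pyrrol-5(1H)-one; 12 trimethylsilylacetylene
Product: 14 4-bromo-6-(trimethylsilyl)-1H-indole, via bridged lactone 13 (not isolated)
Conditions: Me3SiC≡CH (10 equiv), PhBr, BHT (trace), sealed tube, 150 °C
Reagents that add atoms: none
Why: Thermal [4+2] cycloaddition of the alkyne across the diene C4=C3a–C7a=C7 of the fused 2-pyranone gives the 2-oxabicyclo[2.2.2]octadienone 13, in which the pyrrole sextet is regained, and 13 at once expels CO2 by retro-[4+2]. The closest known reactions are the alkyne cycloaddition–decarboxylations of pyrano[3,4-b]pyrrol-5(1H)-ones and pyrano[3,4-b]indol-3-ones to indoles and carbazoles, and those of simple 2-pyranones with silylacetylenes to arylsilanes. The benzene ring is closed intermolecularly by a concerted suprafacial [4+2] annulation that forms C4–C5 and C6–C7 in one event, and it is aromatic as soon as CO2 has left, so no sp3 C–Br centre ever exists from which HBr could be lost. No stereocentre survives, since the two bridgeheads of racemic 13 become sp2 carbons. The step needs the silicon-bearing alkyne carbon to bond to C7, which the substrate secures sterically (SiMe3 avoids the C4 bromine and meets only C7–H beside an unsubstituted N1–H) and electronically (bonding through the silicon-bearing carbon places the developing positive charge β to silicon, and this nucleophilic carbon pairs with the oxygen-bearing, electrophilic terminus C7 while the enolate-like C4 closes the second bond). The C4 bromine and the lactone carbonyl lower the diene LUMO toward an unactivated alkyne, and a large excess of the volatile alkyne in a closed vessel makes up for its modest reactivity.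

Step 9
Reactants: 14 4-bromo-6-(trimethylsilyl)-1H-indole
Product: 17 2,3,4,6-tetrabromo-1H-indole (the target), via 3,4-dibromo silylindole 15 (not isolated), via 2,3,4-tribromo silylindole 16 (not isolated)
Conditions: NBS (2.05 equiv), silica gel, CH2Cl2, 0 °C, dark; then Br2 (1.05 equiv), 0 °C to rt
Reagents that add atoms: N-bromosuccinimide, O=C1CCC(=O)N1Br; bromine, BrBr
Why: Electrophilic substitution in the order of intrinsic reactivity, in which NBS brominates the enamine carbon C3 and then C2 as in the usual conversion of indoles into 2,3-dibromoindoles, and Br2 then attacks the silicon-bearing C6, where the β-silicon effect stabilises the ipso σ-complex and Me3SiBr leaves (ipso-bromodesilylation of an aryltrimethylsilane), while the C–H positions C5 and C7 are by then deactivated by three ring bromines.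

**Compound list**
1 | 1-tosyl-1H-pyrrole | Cc1ccc(cc1)S(=O)(=O)n1cccc1 | starting material
2 | acetyl chloride | CC(=O)Cl | starting material
3 | 1-(1-tosyl-1H-pyrrol-3-yl)ethan-1-one | CC(=O)c1ccn(c1)S(=O)(=O)c1ccc(C)cc1 | intermediate
4 | methyl 2-(1-tosyl-1H-pyrrol-3-yl)acetate | COC(=O)Cc1ccn(c1)S(=O)(=O)c1ccc(C)cc1 | intermediate
5 | methyl 2-(1H-pyrrol-3-yl)acetate | COC(=O)Cc1cc[nH]c1 | intermediate
6 | [3-(2-methoxy-2-oxoethyl)-1H-pyrrol-2-yl]methylidene(dimethyl)ammonium chloride | COC(=O)Cc1cc[nH]c1C=[N+](C)C.[Cl-] | intermediate (not isolated)
7 | methyl 2-(2-formyl-1H-pyrrol-3-yl)acetate | COC(=O)Cc1cc[nH]c1C=O | intermediate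
8 | 2-(2-formyl-1H-pyrrol-3-yl)acetic acid | OC(=O)Cc1cc[nH]c1C=O | intermediate
9 | acetic 2-(2-formyl-1H-pyrrol-3-yl)acetic anhydride | CC(=O)OC(=O)Cc1cc[nH]c1C=O | intermediate (not isolated)
10 | pyrano[3,4-b]pyrrol-5(1H)-one | O=C1C=C2C=CNC2=CO1 | intermediate
11 | 4-bromopyrano[3,4-b]pyrrol-5(1H)-one | O=C1C(Br)=C2C=CNC2=CO1 | intermediate
12 | trimethylsilylacetylene (ethynyltrimethylsilane) | C#C[Si](C)(C)C | starting material
13 | 4-bromo-6-(trimethylsilyl)-4,7-dihydro-1H-7,4-(epoxymethano)indol-9-one (O on C7, C=O on C4; racemic, one enantiomer written) | O=C1O[C@@H]2C(=C[C@@]1(Br)c1cc[nH]c12)[Si](C)(C)C | intermediate (not isolated)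
14 | 4-bromo-6-(trimethylsilyl)-1H-indole | C[Si](C)(C)c1cc(Br)c2cc[nH]c2c1 | intermediate
15 | 3,4-dibromo-6-(trimethylsilyl)-1H-indole | C[Si](C)(C)c1cc(Br)c2c(Br)c[nH]c2c1 | intermediate (not isolated)
16 | 2,3,4-tribromo-6-(trimethylsilyl)-1H-indole | C[Si](C)(C)c1cc(Br)c2c(Br)c(Br)[nH]c2c1 | intermediate (not isolated)
17 | 2,3,4,6-tetrabromo-1H-indole | Brc1cc(Br)c2c(Br)c(Br)[nH]c2c1 | target

Total step count: 9. Longest linear sequence: 9 steps (1 to 17).

**Steps most likely to fail**

**Step 8 (key step).**
- *Risk:* the cycloaddition may be too slow for an alkyne without an activating group, so thermal breakdown of the N–H bromodiene overtakes it. Orientation control may also erode at the temperature that is needed.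
- *Fallback:* this changes the diene, not the heating, and sets out from 11.
- The nitrogen of 11 is acylated (ClCO2Me, Et3N, catalytic DMAP, CH2Cl2, 0 °C) to methyl 4-bromo-5-oxopyrano[3,4-b]pyrrole-1(5H)-carboxylate F1.
- With the nitrogen lone pair tied up in the carbamate, the push–pull stabilisation from N1 to the C5 carbonyl is lost. The diene comes closer to a true pyrrole 2,3-quinodimethane and its LUMO drops.
- The reaction with 12 then becomes an inverse-electron-demand cycloaddition that should run at a clearly lower temperature (toluene, sealed tube, about 110 °C). After loss of CO2 it should give methyl 4-bromo-6-(trimethylsilyl)-1H-indole-1-carboxylate F2.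
- K2CO3 in MeOH at rt removes the carbamate without touching the aryl–silicon bond, and the route is rejoined at 14.

**Step 7.**
- *Risk:* site selectivity may be lost. The free N–H pyrrole part may be brominated at C3 or C2, or the enamine-like C7 may react, in competition with C4. Bromination may also run on past the monobromide.
- *Fallback:* this sets out from 10, which is converted with Boc2O and catalytic DMAP in MeCN into tert-butyl 5-oxopyrano[3,4-b]pyrrole-1(5H)-carboxylate F3.
- The carbamate withdraws the nitrogen donation on which C2, C3 and C7 depend, whereas C4 keeps the donation from O6.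
- NBS (CH2Cl2, 0 °C) should then give tert-butyl 4-bromo-5-oxopyrano[3,4-b]pyrrole-1(5H)-carboxylate F4.
- TFA in CH2Cl2 at 0 °C removes the Boc group, and the route is rejoined at 11.

**Step 9.**
- *Risk:* in the third bromination, C–H substitution at C5 or C7, or protodesilylation by adventitious HBr, may compete with ipso attack at C6. The sensitive 2,3-dibromoindole stage may also degrade oxidatively.
- *Fallback:* the electrophilic exchange of silicon for bromine is replaced by a copper-mediated exchange of boron for bromine. Its site is fixed by the C–B bond, and it is carried out before the pyrrole ring is brominated. It sets out from 11.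
- Compound 11 is heated with commercial 2-ethynyl-4,4,5,5-tetramethyl-1,3,2-dioxaborolane (PhBr, sealed tube, 150 °C). This is a 2-pyranone/alkynylboronate cycloaddition in which the bulky boronate again stays away from the C4 bromine. It should give 4-bromo-6-(4,4,5,5-tetramethyl-1,3,2-dioxaborolan-2-yl)-1H-indole F5.
- CuBr2 (3 equiv) in MeOH/H2O at 80 °C converts the boronate into 4,6-dibromo-1H-indole F6.
- NBS (2 equiv, silica gel, CH2Cl2, 0 °C) brominates C3 and then C2, by way of 3,4,6-tribromo-1H-indole F7. The route is rejoined at its end, 17.

**Further compounds**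
F1 | step 8 | methyl 4-bromo-5-oxopyrano[3,4-b]pyrrole-1(5H)-carboxylate | O=C1C(Br)=C2C=CN(C(=O)OC)C2=CO1
F2 | step 8 | methyl 4-bromo-6-(trimethylsilyl)-1H-indole-1-carboxylate | COC(=O)n1ccc2c(Br)cc(cc12)[Si](C)(C)C
F3 | step 7 | tert-butyl 5-oxopyrano[3,4-b]pyrrole-1(5H)-carboxylate | O=C1C=C2C=CN(C(=O)OC(C)(C)C)C2=CO1
F4 | step 7 | tert-butyl 4-bromo-5-oxopyrano[3,4-b]pyrrole-1(5H)-carboxylate | O=C1C(Br)=C2C=CN(C(=O)OC(C)(C)C)C2=CO1
F5 | step 9 | 4-bromo-6-(4,4,5,5-tetramethyl-1,3,2-dioxaborolan-2-yl)-1H-indole | CC1(C)OB(OC1(C)C)c1cc(Br)c2cc[nH]c2c1
F6 | step 9 | 4,6-dibromo-1H-indole | Brc1cc(Br)c2cc[nH]c2c1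
F7 | step 9 | 3,4,6-tribromo-1H-indole | Brc1cc(Br)c2c(Br)c[nH]c2c1
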